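**Plan**
- Retrosynthesis: the O9 acetyl group, the O14 (R)-2-methylbutanoyl group and the C1–C10 oxirane are removed first. The ring is then cut at C3–C4, the chain at C4=C5, C9–C10 and C7–C11, and the diene at C1–C2.
- Enabling feature: in the ten-membered ring the trisubstituted enoate C4=C5 carries the ring methylene C3 on C4, cis to C6, and C3 is bonded to a second methylene (C2). C3–C4 is therefore an sp3–sp2 bond that a primary C3 borane (from a terminal C2=C3 vinyl group) and a (Z)-C4–Br enoate can form with retention.
- Forward: lactone 3 (C5–C9) and bromodiene 9 (C10, C14, C1–C3) are joined at C9–C10, and C4/C15 are added by a bromo-Wittig reaction. The only ring, the ten-membered carbocycle, closes at C3–C4, and the epoxide and the two esters come last.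
- Stereochemistry: C7 from a rhodium/(S)-BINAP conjugate addition, C9 from a Corey–Bakshi–Shibata reduction, C1/C10 from a Sharpless epoxidation of the E-alkene (E geometry from anti-bromination and stereoretentive coupling). The acyl stereocentre comes from (R)-2-methylbutanoic acid, and the ring-cis C4=C5 geometry from the (Z)-selective Wittig step.

Key step: step 12

Remark: atom labels follow the ring of the target (C7 bears isopropenyl C11–C13, C4 bears the ester carbon C15, C10 bears C14H2O, C9 bears the acetate). Bromine addition to methyl propiolate is assumed to give mainly the (E)-dibromide, the minor (Z)-isomer being removed by distillation.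

**Step 1**
Reactants: 1 5,6-dihydro-2H-pyran-2-one; 2 isopropenylboronic acid pinacol ester
Product: 3 (S)-4-isopropenyl-oxan-2-one
Conditions: [Rh(cod)OH]2 (2.5 mol%), (S)-BINAP (6 mol%), dioxane/H2O 10:1, 60 °C
Reagents that add atoms: none
Why: Rhodium-catalysed asymmetric conjugate addition (Hayashi–Miyaura reaction) of the alkenylrhodium species to the β-carbon of the unsaturated lactone; (S)-BINAP is expected, by the enantioface model established for cyclic enones and enoates, to set C7 (lactone C4) as S, and the antipodal ligand would be taken if the sense proved opposite.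

**Step 2**
Reactants: 4 methyl propiolate
Product: 5 methyl (E)-2,3-dibromoprop-2-enoate
Conditions: Br2 (1.0 equiv), CH2Cl2, 0 °C → rt, dark; distillation
Reagents that add atoms: bromine, BrBr
Why: Electrophilic anti-addition of bromine to the alkyne should give the trans-dibromide, which places the C3 bromine cis to the ester carbon (future C14).

**Step 3**
Reactants: 5 methyl (E)-2,3-dibromoprop-2-enoate; 6 tributyl(vinyl)stannane
Product: 7 methyl (E)-2-bromopenta-2,4-dienoate
Conditions: Pd2(dba)3 (2.5 mol%), AsPh3 (10 mol%), CuI (10 mol%), 6 (1.0 equiv), NMP, rt, dark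
Reagents that add atoms: none
Why: Stille coupling in which zerovalent palladium inserts into the more electron-poor, less hindered β-C–Br bond and couples with retention, so the vinyl group (C2=C3) ends cis to the ester carbon and trans to the remaining bromine, which marks the later C9 position.

**Step 4**
Reactants: 7 methyl (E)-2-bromopenta-2,4-dienoate
Product: 8 (E)-2-bromopenta-2,4-dien-1-ol
Conditions: i-Bu2AlH (2.2 equiv), CH2Cl2, −78 °C; aqueous Rochelle salt
Reagents that add atoms: none
Why: 1,2-Reduction of the enoate by the aluminium hydride at low temperature gives the allylic alcohol and should leave the alkenyl bromide and the alkene geometry untouched.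

**Step 5**
Reactants: 8 (E)-2-bromopenta-2,4-dien-1-ol
Product: 9 (E)-2-bromopenta-2,4-dienyl tert-butyldimethylsilyl ether
Conditions: TBSCl, imidazole, CH2Cl2, 0 °C → rt
Reagents that add atoms: tert-butyl(chloro)dimethylsilane, CC(C)(C)[Si](C)(C)Cl
Why: Standard silylation of a primary alcohol; the silyl ether makes the fragment compatible with the organolithium chemistry of the next step.

**Step 6**
Reactants: 9 bromodiene silyl ether; 3 (S)-4-isopropenyl-oxan-2-one
Product: 11 hydroxy dienone (C5–OH, C9=O, E-C10=C1, terminal C2=C3), via dienyllithium 10 (not isolated)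
Conditions: t-BuLi (2.05 equiv), Et2O, −78 °C, 20 min; then 3 (0.9 equiv), −78 °C; sat. aq NH4Cl at −78 °C
Reagents that add atoms: none
Why: Bromine–lithium exchange with retention of alkene geometry, then organolithium addition to the lactone carbonyl at −78 °C, where single addition is the rule for six-membered lactones, forms C9–C10 with C9 trans to C2 and releases the ring-opened hydroxy ketone on protonation.

**Step 7**
Reactants: 11 hydroxy dienone
Product: 12 keto aldehyde (C5 aldehyde)
Conditions: Dess–Martin periodinane [1,1,1-triacetoxy-1,1-dihydro-1,2-benziodoxol-3(1H)-one], pyridine, CH2Cl2, 0 °C → rt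
Reagents that add atoms: none
Why: Dess–Martin oxidation of the primary alcohol under near-neutral conditions gives the aldehyde without touching the dienone, the silyl ether or C7, which is not α to either carbonyl group.

**Step 8**
Reactants: 13 methyl (triphenylphosphoranylidene)acetate
Product: 15 methyl bromo(triphenylphosphoranylidene)acetate, via phosphonium bromide 14 (not isolated)
Conditions: Br2 (1.0 equiv), CH2Cl2, 0 °C; then aq NaOH, 0 °C
Reagents that add atoms: bromine, BrBr
Why: Halogenation of a stabilised ylide at carbon gives the α-bromophosphonium salt, which hydroxide deprotonates to the isolable α-bromo ylide.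

**Step 9**
Reactants: 12 keto aldehyde; 15 methyl bromo(triphenylphosphoranylidene)acetate
Product: 16 (Z)-α-bromoenoate dienone
Conditions: 15 (1.3 equiv), CH2Cl2, rt, dark
Reagents that add atoms: none
Why: Wittig olefination with a stabilised α-bromo ylide should react only at the aldehyde (the conjugated ketone is inert) and place the ester trans to C6, giving the (Z)-bromoenoate with bromine cis to C6.

**Step 10**
Reactants: 16 (Z)-α-bromoenoate dienone
Product: 17 (9S)-dienyl alcohol
Conditions: (R)-1-methyl-3,3-diphenyl-tetrahydro-1H,3H-pyrrolo[1,2-c][1,3,2]oxazaborole (0.2 equiv), catecholborane (1.5 equiv), toluene, −78 °C; MeOH, pH 7 buffer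
Reagents that add atoms: none
Why: Corey–Bakshi–Shibata reduction in which the oxazaborolidine binds the ketone with the α-branched dienyl group as the large substituent and the C8 methylene as the small one, so the (R)-catalyst should deliver hydride to the face that makes C9 S; catecholborane at −78 °C should spare the alkenes and the ester.

**Step 11**
Reactants: 17 (9S)-dienyl alcohol
Product: 18 bis-silyl ether (cyclisation precursor)
Conditions: TBSOTf, 2,6-lutidine, CH2Cl2, −78 °C
Reagents that add atoms: tert-butyldimethylsilyl trifluoromethanesulfonate, CC(C)(C)[Si](C)(C)OS(=O)(=O)C(F)(F)F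
Why: Silylation of the hindered secondary alcohol with the silyl triflate; a silyl ether is chosen over the acetate because an allylic ester at C9 could ionise with zerovalent palladium in the next step and could migrate to O14 once that oxygen is freed.

**Step 12**
Reactants: 18 bis-silyl ether
Product: 20 ten-membered diene, via C3 alkylborane 19 (not isolated)
Conditions: disiamylborane [bis(3-methylbutan-2-yl)borane] (1.5 equiv, fresh solution), THF, 0 °C → rt; then syringe-pump addition (10 h) to PdCl2(dppf) (20 mol%), AsPh3 (40 mol%), Cs2CO3 (3 equiv), DMF/THF/H2O, 50 °C, about 1 mM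
Reagents that add atoms: none
Why: The hindered dialkylborane adds anti-Markovnikov to the monosubstituted C2=C3 vinyl group and places boron on C3, while the 1,1-disubstituted isopropenyl group on the branched C7 and the trisubstituted C1=C10 and C4=C5 bonds should not react. Zerovalent palladium formed from PdCl2(dppf) then inserts into the C4–Br bond with retention, base-assisted transmetalation transfers only the primary alkyl group, and reductive elimination forms C3–C4; the closest known reaction type is the B-alkyl Suzuki–Miyaura macrocyclisation of a hydroborated terminal alkene onto an alkenyl halide. The ten-membered carbocycle closes by reductive elimination from an eleven-membered alkyl(alkenyl)palladacycle, an sp3–sp2 closure in which C4=C5 stays inside the ring. No stereocentre is created: the ring-cis geometry of C4=C5 follows from retention at C4 of the (Z)-bromoenoate, and C7, C9 and the E geometry of C1=C10 are carried through. The step needs chemoselective hydroboration, which the choice of disiamylborane and the shielding of the isopropenyl group at C7 should secure, and ring closure over oligomerisation, which slow addition at high dilution and the wide-bite-angle dppf ligand should favour; the silyl ether at C9 cannot form a π-allyl complex.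

**Step 13**
Reactants: 20 ten-membered diene
Product: 21 macrocyclic allylic alcohol (C14–OH)
Conditions: HF·pyridine, pyridine, THF, 0 °C
Reagents that add atoms: none
Why: Selective desilylation, in which buffered fluoride should cleave the primary allylic silyl ether much faster than the hindered secondary one at C9.

**Step 14**
Reactants: 21 macrocyclic allylic alcohol
Product: 22 (1R,10S)-epoxy alcohol
Conditions: Ti(OiPr)4 (20 mol%), L-(+)-diethyl tartrate (24 mol%), t-BuOOH (2 equiv), 4 Å molecular sieves, CH2Cl2, −20 °C
Reagents that add atoms: tert-butyl hydroperoxide, CC(C)(C)OO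
Why: Sharpless asymmetric epoxidation, in which the titanium tartrate binds C14–OH and delivers oxygen only to C1=C10; L-(+)-tartrate, the enantiomer that converts (E)-hex-2-en-1-ol into its (2S,3S)-epoxide, should add oxygen to the face that makes C1 R and C10 S, and the E geometry keeps C2 and C9 trans on the oxirane.

**Step 15**
Reactants: 22 epoxy alcohol; 23 (R)-2-methylbutanoic acid
Product: 24 C14 (R)-2-methylbutanoate
Conditions: 23 (1.5 equiv), N,N'-dicyclohexylcarbodiimide, 4-(dimethylamino)pyridine (10 mol%), CH2Cl2, 0 °C → rt
Reagents that add atoms: none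
Why: Steglich esterification of the primary epoxy alcohol; the acid has no activating α-substituent, so its stereocentre is expected to survive carbodiimide activation at 0 °C.

**Step 16**
Reactants: 24 C14 (R)-2-methylbutanoate
Product: 25 C9 alcohol
Conditions: HF·pyridine (excess), THF, 0 °C → rt
Reagents that add atoms: none
Why: Fluoride-mediated cleavage of the secondary silyl ether under mildly acidic conditions, which the trisubstituted epoxide (flanked by electron-withdrawing oxygen substituents) and both esters should tolerate.

**Step 17**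
Reactants: 25 C9 alcohol
Product: 26 target compound CNP0352790.1
Conditions: Ac2O, pyridine, 4-(dimethylamino)pyridine (cat.), CH2Cl2, 0 °C → rt
Reagents that add atoms: acetic anhydride, CC(=O)OC(C)=O
Why: O-Acetylation under nucleophilic catalysis forms the C9 acetate with retention, since the C9–O bond is not broken.

**Compound list**
1 | 5,6-dihydro-2H-pyran-2-one | O=C1C=CCCO1 | starting material
2 | isopropenylboronic acid pinacol ester | C=C(C)B1OC(C)(C)C(C)(C)O1 | starting material
3 | (4S)-4-(prop-1-en-2-yl)oxan-2-one | C=C(C)[C@H]1CCOC(=O)C1 | intermediate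
4 | methyl propiolate | C#CC(=O)OC | starting material
5 | methyl (E)-2,3-dibromoprop-2-enoate | Br/C=C(/Br)C(=O)OC | intermediate
6 | tributyl(vinyl)stannane | C=C[Sn](CCCC)(CCCC)CCCC | starting material
7 | methyl (E)-2-bromopenta-2,4-dienoate | C=C/C=C(/Br)C(=O)OC | intermediate
8 | (E)-2-bromopenta-2,4-dien-1-ol | C=C/C=C(/Br)CO | intermediate
9 | (E)-[(2-bromopenta-2,4-dien-1-yl)oxy](tert-butyl)dimethylsilane | C=C/C=C(/Br)CO[Si](C)(C)C(C)(C)C | intermediate
10 | (Z)-{1-[(tert-butyldimethylsilyl)oxy]penta-2,4-dien-2-yl}lithium (lithium trans to the vinyl group) | C=C/C=C(/[Li])CO[Si](C)(C)C(C)(C)C | intermediate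
11 | (4E,7S)-4-{[(tert-butyldimethylsilyl)oxy]methyl}-9-hydroxy-7-(prop-1-en-2-yl)nona-1,3-dien-5-one | C=C(C)[C@@H](CCO)CC(=O)/C(CO[Si](C)(C)C(C)(C)C)=C/C=C | intermediate
12 | (3S,6E)-6-{[(tert-butyldimethylsilyl)oxy]methyl}-5-oxo-3-(prop-1-en-2-yl)nona-6,8-dienal | C=C(C)[C@@H](CC=O)CC(=O)/C(CO[Si](C)(C)C(C)(C)C)=C/C=C | intermediate
13 | methyl (triphenyl-λ5-phosphanylidene)acetate | COC(=O)C=P(c1ccccc1)(c1ccccc1)c1ccccc1 | starting material
14 | (1-bromo-2-methoxy-2-oxoethyl)triphenylphosphonium bromide | COC(=O)C(Br)[P+](c1ccccc1)(c1ccccc1)c1ccccc1.[Br-] | intermediate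
15 | methyl 2-bromo-2-(triphenyl-λ5-phosphanylidene)acetate | COC(=O)C(Br)=P(c1ccccc1)(c1ccccc1)c1ccccc1 | intermediate
16 | methyl (2Z,5S,8E)-2-bromo-8-{[(tert-butyldimethylsilyl)oxy]methyl}-7-oxo-5-(prop-1-en-2-yl)undeca-2,8,10-trienoate | C=C(C)[C@@H](C/C=C(\Br)C(=O)OC)CC(=O)/C(CO[Si](C)(C)C(C)(C)C)=C/C=C | intermediate
17 | methyl (2Z,5S,7S,8E)-2-bromo-8-{[(tert-butyldimethylsilyl)oxy]methyl}-7-hydroxy-5-(prop-1-en-2-yl)undeca-2,8,10-trienoate | C=C(C)[C@@H](C/C=C(\Br)C(=O)OC)C[C@H](O)/C(CO[Si](C)(C)C(C)(C)C)=C/C=C | intermediate
18 | methyl (2Z,5S,7S,8E)-2-bromo-7-[(tert-butyldimethylsilyl)oxy]-8-{[(tert-butyldimethylsilyl)oxy]methyl}-5-(prop-1-en-2-yl)undeca-2,8,10-trienoate | C=C(C)[C@@H](C/C=C(\Br)C(=O)OC)C[C@H](O[Si](C)(C)C(C)(C)C)/C(CO[Si](C)(C)C(C)(C)C)=C/C=C | intermediate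
19 | methyl (2Z,5S,7S,8E)-11-[bis(3-methylbutan-2-yl)boranyl]-2-bromo-7-[(tert-butyldimethylsilyl)oxy]-8-{[(tert-butyldimethylsilyl)oxy]methyl}-5-(prop-1-en-2-yl)undeca-2,8-dienoate | C=C(C)[C@@H](C/C=C(\Br)C(=O)OC)C[C@H](O[Si](C)(C)C(C)(C)C)/C(CO[Si](C)(C)C(C)(C)C)=C/CCB(C(C)C(C)C)C(C)C(C)C | intermediate
20 | methyl (7S,9S)-9-[(tert-butyldimethylsilyl)oxy]-10-{[(tert-butyldimethylsilyl)oxy]methyl}-7-(prop-1-en-2-yl)cyclodeca-1(10),4-diene-4-carboxylate (target numbering; C3 and C6 cis on C4=C5, C2 and C9 trans on C1=C10) | C=C(C)[C@H]1C/C=C(/C(=O)OC)CC/C=C(\CO[Si](C)(C)C(C)(C)C)[C@@H](O[Si](C)(C)C(C)(C)C)C1 | intermediate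
21 | methyl (7S,9S)-9-[(tert-butyldimethylsilyl)oxy]-10-(hydroxymethyl)-7-(prop-1-en-2-yl)cyclodeca-1(10),4-diene-4-carboxylate (target numbering, alkene geometries as in 20) | C=C(C)[C@H]1C/C=C(/C(=O)OC)CC/C=C(\CO)[C@@H](O[Si](C)(C)C(C)(C)C)C1 | intermediate
22 | methyl (1R,7S,9S,10S)-9-[(tert-butyldimethylsilyl)oxy]-1,10-epoxy-10-(hydroxymethyl)-7-(prop-1-en-2-yl)cyclodec-4-ene-4-carboxylate (target numbering) | C=C(C)[C@H]1C/C=C(/C(=O)OC)CC[C@H]2O[C@]2(CO)[C@@H](O[Si](C)(C)C(C)(C)C)C1 | intermediate
23 | (R)-2-methylbutanoic acid | CC[C@@H](C)C(=O)O | starting material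
24 | methyl (1R,7S,9S,10S)-9-[(tert-butyldimethylsilyl)oxy]-1,10-epoxy-10-({[(2R)-2-methylbutanoyl]oxy}methyl)-7-(prop-1-en-2-yl)cyclodec-4-ene-4-carboxylate (target numbering) | C=C(C)[C@H]1C/C=C(/C(=O)OC)CC[C@H]2O[C@]2(COC(=O)[C@H](C)CC)[C@@H](O[Si](C)(C)C(C)(C)C)C1 | intermediate
25 | methyl (1R,7S,9S,10R)-1,10-epoxy-9-hydroxy-10-({[(2R)-2-methylbutanoyl]oxy}methyl)-7-(prop-1-en-2-yl)cyclodec-4-ene-4-carboxylate (target numbering; C10 is unchanged in space, only its descriptor changes with the free hydroxyl group) | C=C(C)[C@H]1C/C=C(/C(=O)OC)CC[C@H]2O[C@]2(COC(=O)[C@H](C)CC)[C@@H](O)C1 | intermediate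
26 | CNP0352790.1, methyl (1R,7S,9S,10S)-9-acetoxy-1,10-epoxy-10-({[(2R)-2-methylbutanoyl]oxy}methyl)-7-(prop-1-en-2-yl)cyclodec-4-ene-4-carboxylate (target numbering) | C=C(C)[C@H]1C/C=C(/C(=O)OC)CC[C@H]2O[C@]2(COC(=O)[C@H](C)CC)[C@@H](OC(C)=O)C1 | target

**Step count**
Total: 17 steps. Longest linear sequence: 15 steps (methyl propiolate 4 to 26 through steps 2–7 and 9–17).

**Steps most likely to fail**

Step 12. The hydroboration may not discriminate fully between the diene terminus and the isopropenyl group. Transmetalation of the hindered alkyl(disiamyl)borane may also be slow enough that intermolecular coupling, protodeboronation and β-hydride elimination outrun closure of the strained ten-membered ring. The fallback sets out from 18 and separates nucleophile formation from ring closure. Hydroboration with disiamylborane followed by oxidation with NaBO3·4H2O (THF/H2O, rt) would give the primary C3 alcohol F1, which can be freed of any regioisomer by chromatography. I2, PPh3 and imidazole (CH2Cl2, 0 °C) would convert it into the primary iodide F2. Zinc insertion (Zn dust, LiCl, THF, 25–40 °C, conditions under which an alkenyl bromide should be inert) would give the alkylzinc iodide F3. Slow addition of F3 to PdCl2(dppf) in THF/NMP at 40 °C (intramolecular Negishi coupling, no base) would form the same C3–C4 bond and return to the route at 20.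

Step 14. Facial selectivity may be poor or reversed, because a given conformer of the ten-membered ring exposes only one face of the E-configured C1=C10 bond and the bulky silyloxy group at C9 lies next to the titanium-bound hydroxymethyl group; a slow reaction would also give the epoxy alcohol time to open. The fallback sets out from 20 and uses a non-directed, catalyst-controlled oxygen transfer. Shi epoxidation with 1,2:4,5-di-O-isopropylidene-β-D-erythro-2,3-hexodiulo-2,6-pyranose (the D-fructose-derived ketone), Oxone (2KHSO5·KHSO4·K2SO4) and K2CO3 in MeCN/dimethoxymethane/aqueous buffer at 0 °C is expected to attack the trisubstituted C1=C10 bond in preference to the isopropenyl group and the enoate. By analogy with (E)-β-methylstyrene, which gives the (R,R)-oxide with this ketone, it should add oxygen to the same face as L-(+)-tartrate and give the bis-silyl epoxide F4. Selective cleavage of the primary silyl ether of F4 with buffered HF·pyridine (pyridine, THF, 0 °C) would return to the route at 22.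

Step 6. The dienyllithium may add a second time to the liberated dienone, may enolise the lactone, or may decompose by loss of silanolate before it is trapped. The fallback sets out from 3 and changes the acyl acceptor. Aminolysis with MeNH(OMe)·HCl and AlMe3 (CH2Cl2, 0 °C → rt) would give the hydroxy N-methoxy-N-methyl amide F5. Treatment of F5 with two equivalents of dienyllithium 10 (from 9 as in step 6, the first equivalent being consumed by the hydroxyl group) in Et2O/THF at −78 °C, followed by aqueous NH4Cl, would stop cleanly at the ketone stage, as is usual for Weinreb amides, and return to the route at 11.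

**Further compounds**
F1 | step 12 | methyl (2Z,5S,7S,8E)-2-bromo-7-[(tert-butyldimethylsilyl)oxy]-8-{[(tert-butyldimethylsilyl)oxy]methyl}-11-hydroxy-5-(prop-1-en-2-yl)undeca-2,8-dienoate | C=C(C)[C@@H](C/C=C(\Br)C(=O)OC)C[C@H](O[Si](C)(C)C(C)(C)C)/C(CO[Si](C)(C)C(C)(C)C)=C/CCO
F2 | step 12 | methyl (2Z,5S,7S,8E)-2-bromo-7-[(tert-butyldimethylsilyl)oxy]-8-{[(tert-butyldimethylsilyl)oxy]methyl}-11-iodo-5-(prop-1-en-2-yl)undeca-2,8-dienoate | C=C(C)[C@@H](C/C=C(\Br)C(=O)OC)C[C@H](O[Si](C)(C)C(C)(C)C)/C(CO[Si](C)(C)C(C)(C)C)=C/CCI
F3 | step 12 | alkylzinc iodide derived from F2 (C3–ZnI) | C=C(C)[C@@H](C/C=C(\Br)C(=O)OC)C[C@H](O[Si](C)(C)C(C)(C)C)/C(CO[Si](C)(C)C(C)(C)C)=C/CC[Zn]I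
F4 | step 14 | methyl (1R,7S,9S,10S)-9-[(tert-butyldimethylsilyl)oxy]-10-{[(tert-butyldimethylsilyl)oxy]methyl}-1,10-epoxy-7-(prop-1-en-2-yl)cyclodec-4-ene-4-carboxylate (target numbering) | C=C(C)[C@H]1C/C=C(/C(=O)OC)CC[C@H]2O[C@]2(CO[Si](C)(C)C(C)(C)C)[C@@H](O[Si](C)(C)C(C)(C)C)C1
F5 | step 6 | (3S)-5-hydroxy-N-methoxy-N-methyl-3-(prop-1-en-2-yl)pentanamide | C=C(C)[C@@H](CCO)CC(=O)N(C)OC
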